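**Retrosynthetic overview**

1. Labels: C7 and C7' are the benzylic OCH carbons on ring A (phenol) and ring B (prenyl ether), C8 and C8' the ring-fusion CH carbons, C9 (on C8) and C9' (on C8') the OCH2 carbons; ring 1 is O1–C7–C8–C8'–C9', ring 2 is O2–C7'–C8'–C8–C9; the target is the 7R,8S,7'R,8'S isomer with both aryl groups exo.
2. Feature: ring 1 carries on C8 the exocyclic carbon C9; at the acid level C9 is the carbonyl of a γ-lactone closed through O2 onto C7', and a tetrahydrofuran with an exocyclic acyl carbon is what Wolff ring contraction of a 3-diazotetrahydropyran-4-one delivers.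
3. Disconnections: ring 2 ether ⇐ 1,4-diol ⇐ cis-fused lactone ⇐ 2,5-trans 2-(ring A aryl)-3-diazo-5-[hydroxy(ring B aryl)methyl]pyran-4-one (C8–C8' by 1,2-shift of C8', C9–O2 by ketene capture).
4. Diazo ketone ⇐ diazo transfer at C8 of the O-silylated aldol ⇐ reductive aldol (C8'–C7') of an (R)-2-aryl-2,3-dihydropyran-4-one with O-prenylvanillin, equilibrated as the zinc aldolate ⇐ catalytic hetero-Diels–Alder reaction of O-silylvanillin (C7).
5. Ring order: pyranone first; ring 1 by contraction together with ring 2 as lactone; ring 2 then reduced and closed again as the ether; the phenol is freed last.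

Key step: step 7

Notation: ArA = 3-methoxy-4-(triisopropylsilyloxy)phenyl; ArB = 3-methoxy-4-(3-methylbut-2-enyloxy)phenyl.

Assumption: the catalyst from Ti(OiPr)4 and (R)-BINOL is taken to direct the diene to the Re face of the aldehyde and so to give the (R)-dihydropyranone; if the sense is the opposite, (S)-BINOL is used in step 3 and nothing else changes.

**Route**

Step 1
Reactants: 1 vanillin
Product: 2 3-methoxy-4-(triisopropylsilyloxy)benzaldehyde
Conditions: iPr3SiCl, imidazole, DMF, 23 °C
Reagents that add atoms: triisopropylsilyl chloride, CC(C)[Si](Cl)(C(C)C)C(C)C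
Why: Imidazole-promoted O-silylation masks the phenol as a hindered aryl silyl ether that should withstand hydride, amide base, brief acid and irradiation and is cleaved by fluoride in the last step.

Step 2
Reactants: 1 vanillin; 3 prenyl bromide
Product: 4 3-methoxy-4-(3-methylbut-2-enyloxy)benzaldehyde
Conditions: K2CO3, DMF, 23 → 50 °C
Reagents that add atoms: prenyl bromide (3), CC(C)=CCBr
Why: Williamson ether synthesis, in which the phenoxide displaces the primary allylic bromide by SN2 at the unsubstituted terminus, so that no rearranged ether is expected.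

Step 3
Reactants: 2 3-methoxy-4-(triisopropylsilyloxy)benzaldehyde; 5 (E)-1-methoxy-3-(trimethylsilyloxy)buta-1,3-diene
Product: 7 (R)-2-ArA-2,3-dihydro-4H-pyran-4-one, via open-chain silyl aldol adduct 6 (not isolated)
Conditions: Ti(OiPr)4 (10 mol %), (R)-BINOL (20 mol %), 4 Å MS, Et2O, −20 °C; then CF3CO2H, CH2Cl2, 0 °C
Reagents that add atoms: (E)-1-methoxy-3-(trimethylsilyloxy)buta-1,3-diene (5), CO/C=C/C(=C)O[Si](C)(C)C
Why: The titanium–BINOL complex should catalyse Mukaiyama aldol addition of the silyloxydiene to the Re face of the aldehyde, and acid then closes the adduct with loss of methanol (hetero-Diels–Alder reaction in its stepwise form), so that C7 is set as R by the catalyst.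

Step 4
Reactants: 7 (R)-2-ArA-2,3-dihydro-4H-pyran-4-one; 4 3-methoxy-4-(3-methylbut-2-enyloxy)benzaldehyde
Product: 10 (2R,5S)-2-ArA-5-[(R)-hydroxy(ArB)methyl]tetrahydro-4H-pyran-4-one (2,5-trans anti aldol), via lithium enolate 8 (not isolated), via chlorozinc aldolate 9 (not isolated)
Conditions: LiBH(sBu)3 (1.05 equiv), THF, −78 °C; ZnCl2 (1.2 equiv), −78 °C; 4 (1.05 equiv), −78 → 0 °C, held at 0 °C; sat. aq NH4Cl; chromatography to remove minor diastereomers
Reagents that add atoms: none
Why: Conjugate hydride addition gives the C9–C8' enolate regiospecifically, and on zinc the aldol addition is reversible, so that this reductive aldol reaction, run under thermodynamic control because kinetic axial attack would be expected to place the side chain cis to the C7 aryl, should settle on the chelated aldolate with the side chain equatorial at C8' (2,5-trans) and ring B equatorial on the chelate ring (anti at C7'), while C7 is not touched.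

Step 5
Reactants: 10 2,5-trans anti aldol
Product: 11 (2R,5S)-2-ArA-5-[(R)-(ArB)(trimethylsilyloxy)methyl]tetrahydro-4H-pyran-4-one
Conditions: Me3SiCl, imidazole, CH2Cl2, 0 °C; filtration through Et3N-deactivated silica
Reagents that add atoms: chlorotrimethylsilane, C[Si](C)(C)Cl
Why: O-Silylation masks the aldol hydroxyl, which as the free alkoxide would be trifluoroacetylated in step 6 and then lost by β-elimination toward C8'.

Step 6
Reactants: 11 silylated aldol; 12 4-acetamidobenzenesulfonyl azide
Product: 15 (2S,5S)-2-ArA-3-diazo-5-[(R)-hydroxy(ArB)methyl]tetrahydro-4H-pyran-4-one (2,5-trans; the C2 descriptor changes by priority only), via trifluoroacetyl ketone 13 (not isolated), via silylated diazo ketone 14 (not isolated)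
Conditions: LiN(SiMe3)2 (1.1 equiv), THF, −78 °C; CF3CO2CH2CF3 (1.2 equiv), −78 °C; sat. aq NH4Cl; then 12, Et3N, H2O (1 equiv), MeCN, 23 °C; then K2CO3 (0.2 equiv), MeOH, 0 °C
Reagents that add atoms: 4-acetamidobenzenesulfonyl azide (12), CC(=O)Nc1ccc(cc1)S(=O)(=O)N=[N+]=[N-]
Why: Kinetic deprotonation at the only α-methylene (C8) and C-trifluoroacetylation activate C8 for detrifluoroacetylative diazo transfer (a Regitz-type diazo transfer in which the adduct fragments at the more electrophilic trifluoroacetyl carbonyl), and brief carbonate methanolysis then frees the C7' hydroxyl without harming the base-stable diazo ketone or the aryl silyl ether.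

Step 7
Reactants: 15 2,5-trans diazo ketone with free C7' hydroxyl
Product: 18 (3R,3aS,6R,6aR)-3-ArB-6-ArA-tetrahydro-1H,3H-furo[3,4-c]furan-1-one (cis-fused lactone), via ketene 16 (not isolated), via lactone enol 17 (not isolated)
Conditions: hν (365 nm LED), dry degassed MeCN (0.01 M), 20 °C
Reagents that add atoms: none
Why: Excitation of the diazo ketone, which the ring holds s-cis, should expel nitrogen in concert with the 1,2-shift of C8' from C9 to C8 (Wolff rearrangement), so that C8' migrates with retention and ring 1 arises by contraction of the pyranone as the ketene 16. Ring 2 closes by 5-exo-dig attack of the C7' hydroxyl on the sp carbon C9 of the ketene, which gives the enol 17 of the lactone. The only new stereocentre, C8, is set when 17 is protonated on carbon: a trans-fused bicyclo[3.3.0] lactone is too strained and C8 stays epimerisable next to the carbonyl, so the cis fusion is the expected outcome, while C7, C8' and C7' are carried over unchanged. The closest known reaction type is the photochemical ring contraction of cyclic 2-diazo ketones with capture of the ketene by an alcohol. The step needs the rearrangement to win over a 1,2-hydride shift from C7 and over insertion into the neighbouring O–H bond, which the locked s-cis geometry and metal-free irradiation at 365 nm (beyond the absorption of the aryl ethers, so that the prenyl ether should not undergo photo-Claisen cleavage) are meant to secure, and it needs the internal hydroxyl to be the only trap, which the dry, dilute, aprotic medium provides.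

Step 8
Reactants: 18 cis-fused lactone
Product: 19 [(2R,3S,4S)-2-ArA-4-[(R)-hydroxy(ArB)methyl]tetrahydrofuran-3-yl]methanol
Conditions: LiAlH4, THF, 0 °C; H2O, aq NaOH
Reagents that add atoms: none
Why: Hydride reduction of the γ-lactone gives the 1,4-diol under basic conditions, with no bond to C7, C8, C8' or C7' broken.

Step 9
Reactants: 19 diol
Product: 21 (1R,3aS,4R,6aS)-1-ArA-4-ArB-tetrahydro-1H,3H-furo[3,4-c]furan, via primary mesylate 20 (not isolated)
Conditions: MeSO2Cl (1.1 equiv), pyridine, CH2Cl2, 0 → 40 °C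
Reagents that add atoms: none
Why: The primary C9 hydroxyl should be sulfonylated faster than the hindered benzylic one, and the C7' hydroxyl then displaces the mesylate in a 5-exo-tet Williamson closure that forms C9–O2 without touching a stereocentre and without the Lewis acid of a lactol reduction, which would endanger the prenyl ether and the two electron-rich benzylic ethers.

Step 10
Reactants: 21 silylated furofuran
Product: 22 target, 2-methoxy-4-[(1R,3aS,4R,6aS)-4-[3-methoxy-4-(3-methylbut-2-enyloxy)phenyl]tetrahydro-1H,3H-furo[3,4-c]furan-1-yl]phenol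
Conditions: Bu4NF, THF, 0 °C; sat. aq NH4Cl
Reagents that add atoms: none
Why: Fluoride cleaves the aryl silicon–oxygen bond, and the molecule holds no other silyl or base-labile group.

**Compound list**

1 | vanillin (4-hydroxy-3-methoxybenzaldehyde) | COc1cc(C=O)ccc1O | starting material
2 | 3-methoxy-4-(triisopropylsilyloxy)benzaldehyde | COc1cc(C=O)ccc1O[Si](C(C)C)(C(C)C)C(C)C | intermediate
3 | prenyl bromide (1-bromo-3-methylbut-2-ene) | CC(C)=CCBr | starting material
4 | 3-methoxy-4-(3-methylbut-2-enyloxy)benzaldehyde | COc1cc(C=O)ccc1OCC=C(C)C | intermediate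
5 | (E)-1-methoxy-3-(trimethylsilyloxy)buta-1,3-diene | CO/C=C/C(=C)O[Si](C)(C)C | starting material
6 | (R,E)-1-methoxy-5-ArA-5-(trimethylsilyloxy)pent-1-en-3-one | COc1cc([C@H](O[Si](C)(C)C)CC(=O)/C=C/OC)ccc1O[Si](C(C)C)(C(C)C)C(C)C | intermediate (not isolated)
7 | (R)-2-ArA-2,3-dihydro-4H-pyran-4-one | COc1cc([C@@H]2OC=CC(=O)C2)ccc1O[Si](C(C)C)(C(C)C)C(C)C | intermediate
8 | lithium (R)-2-ArA-3,6-dihydro-2H-pyran-4-olate (C9=C8' enolate) | COc1cc([C@@H]2OCC=C([O-])C2)ccc1O[Si](C(C)C)(C(C)C)C(C)C.[Li+] | intermediate (not isolated)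
9 | chlorozinc alkoxide of 10 | COc1cc([C@@H]2OC[C@@H]([C@@H](O[Zn]Cl)c3ccc(OCC=C(C)C)c(OC)c3)C(=O)C2)ccc1O[Si](C(C)C)(C(C)C)C(C)C | intermediate (not isolated)
10 | (2R,5S)-2-ArA-5-[(R)-hydroxy(ArB)methyl]tetrahydro-4H-pyran-4-one | COc1cc([C@@H]2OC[C@@H]([C@@H](O)c3ccc(OCC=C(C)C)c(OC)c3)C(=O)C2)ccc1O[Si](C(C)C)(C(C)C)C(C)C | intermediate
11 | (2R,5S)-2-ArA-5-[(R)-(ArB)(trimethylsilyloxy)methyl]tetrahydro-4H-pyran-4-one | COc1cc([C@@H]2OC[C@@H]([C@@H](O[Si](C)(C)C)c3ccc(OCC=C(C)C)c(OC)c3)C(=O)C2)ccc1O[Si](C(C)C)(C(C)C)C(C)C | intermediate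
12 | 4-acetamidobenzenesulfonyl azide | CC(=O)Nc1ccc(cc1)S(=O)(=O)N=[N+]=[N-] | starting material
13 | C8-trifluoroacetyl derivative of 11, drawn as its ring enol | COc1cc([C@@H]2OC[C@@H]([C@@H](O[Si](C)(C)C)c3ccc(OCC=C(C)C)c(OC)c3)C(O)=C2C(=O)C(F)(F)F)ccc1O[Si](C(C)C)(C(C)C)C(C)C | intermediate (not isolated)
14 | (2S,5S)-2-ArA-3-diazo-5-[(R)-(ArB)(trimethylsilyloxy)methyl]tetrahydro-4H-pyran-4-one | COc1cc([C@@H]2OC[C@@H]([C@@H](O[Si](C)(C)C)c3ccc(OCC=C(C)C)c(OC)c3)C(=O)C2=[N+]=[N-])ccc1O[Si](C(C)C)(C(C)C)C(C)C | intermediate (not isolated)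
15 | (2S,5S)-2-ArA-3-diazo-5-[(R)-hydroxy(ArB)methyl]tetrahydro-4H-pyran-4-one | COc1cc([C@@H]2OC[C@@H]([C@@H](O)c3ccc(OCC=C(C)C)c(OC)c3)C(=O)C2=[N+]=[N-])ccc1O[Si](C(C)C)(C(C)C)C(C)C | intermediate
16 | ketene: ring 1 tetrahydrofuran with C8=C9=O, ArA on C7 and the (R)-hydroxy(ArB)methyl group on C8' | COc1cc([C@@H]2OC[C@@H]([C@@H](O)c3ccc(OCC=C(C)C)c(OC)c3)C2=C=O)ccc1O[Si](C(C)C)(C(C)C)C(C)C | intermediate (not isolated)
17 | lactone enol: bicycle with C8=C9(OH)–O2 | COc1cc([C@@H]2OC[C@@H]3C2=C(O)O[C@H]3c2ccc(OCC=C(C)C)c(OC)c2)ccc1O[Si](C(C)C)(C(C)C)C(C)C | intermediate (not isolated)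
18 | (3R,3aS,6R,6aR)-3-ArB-6-ArA-tetrahydro-1H,3H-furo[3,4-c]furan-1-one | COc1cc([C@@H]2OC[C@@H]3[C@H]2C(=O)O[C@H]3c2ccc(OCC=C(C)C)c(OC)c2)ccc1O[Si](C(C)C)(C(C)C)C(C)C | intermediate
19 | [(2R,3S,4S)-2-ArA-4-[(R)-hydroxy(ArB)methyl]tetrahydrofuran-3-yl]methanol | COc1cc([C@@H]2OC[C@@H]([C@@H](O)c3ccc(OCC=C(C)C)c(OC)c3)[C@H]2CO)ccc1O[Si](C(C)C)(C(C)C)C(C)C | intermediate
20 | C9 methanesulfonate of 19 | COc1cc([C@@H]2OC[C@@H]([C@@H](O)c3ccc(OCC=C(C)C)c(OC)c3)[C@H]2COS(C)(=O)=O)ccc1O[Si](C(C)C)(C(C)C)C(C)C | intermediate (not isolated)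
21 | (1R,3aS,4R,6aS)-1-ArA-4-ArB-tetrahydro-1H,3H-furo[3,4-c]furan | COc1cc([C@@H]2OC[C@@H]3[C@H]2CO[C@H]3c2ccc(OCC=C(C)C)c(OC)c2)ccc1O[Si](C(C)C)(C(C)C)C(C)C | intermediate
22 | 2-methoxy-4-[(1R,3aS,4R,6aS)-4-[3-methoxy-4-(3-methylbut-2-enyloxy)phenyl]tetrahydro-1H,3H-furo[3,4-c]furan-1-yl]phenol | COc1cc([C@@H]2OC[C@@H]3[C@H]2CO[C@H]3c2ccc(OCC=C(C)C)c(OC)c2)ccc1O | target

**Step count**

Total: 10 steps. Longest linear sequence: 9 steps (steps 1, 3, 4, 5, 6, 7, 8, 9 and 10 from vanillin).

**Steps most likely to fail**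

Step 7 (key step). The excited diazo ketone may be diverted before the 1,2-shift, by hydride migration from C7 or by insertion into the neighbouring O–H bond, and the ketene may react with itself if the internal capture is slow. The fallback takes the hydroxyl out of the photolysis and lets the solvent trap the ketene. It sets out from 14, which is isolated when the carbonate methanolysis that ends step 6 is left out. Irradiation of 14 at 365 nm in methanol, the standard photochemical Wolff ring contraction with alcohol capture, should give through the silylated ketene F1 the methyl tetrahydrofuran-3-carboxylate F2 as a mixture of C8 epimers. K2CO3 in methanol at 0 °C then removes the silyl group to give the hydroxy ester F3. DBU in toluene at 60 °C should equilibrate C8 and lactonise the cis isomer with loss of methanol, which returns the route at 18.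

Step 4. The aldolate may not reach equilibrium, so that kinetic axial attack leaves the side chain cis to the C7 aryl, or it may lose water or revert on warming. The fallback uses the kinetic preference instead of fighting it and corrects C7 afterwards. It sets out from 2 and 5: with (S)-BINOL in place of (R)-BINOL the conditions of step 3 should give, through the open-chain adduct F4, the (S)-dihydropyranone F5. LiBH(sBu)3 at −78 °C gives the lithium enolate F6, and addition of 4 with a quench at −78 °C (no zinc, no warming) should give mainly the 2,5-cis anti aldol F7, which has the C8' and C7' configurations of 10 and is purified by chromatography. Silylation as in step 5 gives F8. Catalytic DBU in toluene should then open the ring by β-elimination from the C8 enolate to the hydroxy enone F9 and close it again by oxa-Michael addition, which inverts only C7 to the diequatorial isomer and returns the route at 11.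

Step 6. The C8 enolate may expel O1 and open the ring, deprotonation may occur in part at C8', or the silyl ether may be lost so that O-acylation and elimination at C7' set in. The fallback avoids the enolate. It sets out from 11: tert-butoxybis(dimethylamino)methane in toluene at 60 °C can condense only at the C8 methylene and should give the enaminone F10. Diazo transfer from 12 to this enaminone in MeCN, a known route to α-diazo ketones with loss of an N-sulfonylformamidine, returns the route at 14, which the methanolysis of step 6 converts to 15.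

Further compounds
F1 | step 7 | silylated ketene: ring 1 tetrahydrofuran with C8=C9=O and the (R)-(ArB)(trimethylsilyloxy)methyl group on C8' | COc1cc([C@@H]2OC[C@@H]([C@@H](O[Si](C)(C)C)c3ccc(OCC=C(C)C)c(OC)c3)C2=C=O)ccc1O[Si](C(C)C)(C(C)C)C(C)C
F2 | step 7 | methyl 2-ArA-4-[(R)-(ArB)(trimethylsilyloxy)methyl]tetrahydrofuran-3-carboxylate (C8 epimers) | COc1cc([C@@H]2OC[C@@H]([C@@H](O[Si](C)(C)C)c3ccc(OCC=C(C)C)c(OC)c3)C2C(=O)OC)ccc1O[Si](C(C)C)(C(C)C)C(C)C
F3 | step 7 | methyl 2-ArA-4-[(R)-hydroxy(ArB)methyl]tetrahydrofuran-3-carboxylate (C8 epimers) | COc1cc([C@@H]2OC[C@@H]([C@@H](O)c3ccc(OCC=C(C)C)c(OC)c3)C2C(=O)OC)ccc1O[Si](C(C)C)(C(C)C)C(C)C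
F4 | step 4 | (S,E)-1-methoxy-5-ArA-5-(trimethylsilyloxy)pent-1-en-3-one | COc1cc([C@@H](O[Si](C)(C)C)CC(=O)/C=C/OC)ccc1O[Si](C(C)C)(C(C)C)C(C)C
F5 | step 4 | (S)-2-ArA-2,3-dihydro-4H-pyran-4-one | COc1cc([C@H]2OC=CC(=O)C2)ccc1O[Si](C(C)C)(C(C)C)C(C)C
F6 | step 4 | lithium (S)-2-ArA-3,6-dihydro-2H-pyran-4-olate | COc1cc([C@H]2OCC=C([O-])C2)ccc1O[Si](C(C)C)(C(C)C)C(C)C.[Li+]
F7 | step 4 | (2S,5S)-2-ArA-5-[(R)-hydroxy(ArB)methyl]tetrahydro-4H-pyran-4-one (2,5-cis anti aldol) | COc1cc([C@H]2OC[C@@H]([C@@H](O)c3ccc(OCC=C(C)C)c(OC)c3)C(=O)C2)ccc1O[Si](C(C)C)(C(C)C)C(C)C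
F8 | step 4 | trimethylsilyl ether of F7 | COc1cc([C@H]2OC[C@@H]([C@@H](O[Si](C)(C)C)c3ccc(OCC=C(C)C)c(OC)c3)C(=O)C2)ccc1O[Si](C(C)C)(C(C)C)C(C)C
F9 | step 4 | ring-opened (E)-enone ArA–CH=CH–CO–CH(CH2OH)–CH(OSiMe3)ArB | COc1cc(/C=C/C(=O)[C@@H](CO)[C@@H](O[Si](C)(C)C)c2ccc(OCC=C(C)C)c(OC)c2)ccc1O[Si](C(C)C)(C(C)C)C(C)C
F10 | step 6 | (E)-C8-(dimethylaminomethylene) derivative of 11 | COc1cc([C@@H]2OC[C@@H]([C@@H](O[Si](C)(C)C)c3ccc(OCC=C(C)C)c(OC)c3)C(=O)/C2=C/N(C)C)ccc1O[Si](C(C)C)(C(C)C)C(C)C
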